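**Plan**

1. Numbering as in cembrane: C1 (ether carbon with isopropyl), C2=C3, C4 (carbinol), C6 (ketone), C8 (CH–CH3), C11 (CH–OAc), C12 (ether carbon with CH3). Retrosynthesis: acetate off; ring opened at C6–C7 by taking the ketone back to an aldehyde C6–H and a C7=C8 alkene; then C3–C4 (Sonogashira), O–C12 (epoxide opening), C1–C14 (Negishi), C9–C10 (allyl–allyl coupling).
2. Forward: the achiral C7–C14 dienyl iodide is coupled to the isopropyl vinyl iodide; Sharpless epoxidation and epoxy chloride fragmentation give the C1 ethynyl carbinol; Shi epoxidation with 5-exo opening closes the oxolane ring (C1, C14, C13, C12, O); Sonogashira coupling, a second Sharpless epoxidation and hydride opening/alkyne reduction add C4–C6; oxidation, closure of the 14-membered carbocycle and acetylation finish the route.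
3. Stereochemistry: C1 and C4 from tartrate-controlled epoxidations; C11 and C12 from the Shi ketone (inversion at C12); C8 in the ring closure under ligand control; E-C11=C12 from syn-carboalumination; E-C2=C3 from alkoxide-directed trans-hydroalumination.
4. Feature used: the C6 carbonyl lies between two CH2 groups, with the methyl-bearing C8 on one β-carbon and the C4 hydroxyl on the other. The ring is therefore the adduct of an aldehyde C–H bond to a 1,1-disubstituted alkene, with a built-in O4 donor for the metal. The oxolane ring and the E-C2=C3 alkene between the quaternary C1 and C4 pre-fold the chain.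
5. No protecting group is needed at any stage.

Key step: step 16

Remark: which enantiomer of the diphosphine in step 16 gives 8S cannot be derived from precedent and has to be settled by trial (both are equally available); the alkynols and the Grignard solution used as starting materials are taken as purchasable.

Step 1
Reactants: 1 but-3-yn-1-ol
Product: 4 (E)-3-methylpent-2-ene-1,5-diol, via alkenylalane 2 (not isolated), via lithium alkenylalanate 3 (not isolated)
Conditions: Me3Al (3 equiv), Cp2ZrCl2 (25 mol %), CH2Cl2, rt; then n-BuLi, (CH2O)n, THF, −78 °C → rt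
Reagents that add atoms: trimethylaluminium, C[Al](C)C; formaldehyde (from paraformaldehyde), C=O
Why: Zirconium-catalysed carboalumination adds methyl and aluminium syn across the terminal alkyne with methyl on the internal carbon, and the alanate formed with n-BuLi is hydroxymethylated by formaldehyde with retention, which fixes the E geometry of the later C11=C12 alkene (Negishi carboalumination).

Step 2
Reactants: 4 (E)-3-methylpent-2-ene-1,5-diol
Product: 5 (E)-5-chloro-3-methylpent-3-en-1-ol
Conditions: NCS, Me2S, CH2Cl2, −20 → 0 °C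
Reagents that add atoms: N-chlorosuccinimide, ClN1C(=O)CCC1=O
Why: Corey–Kim chlorination: the chlorosulfonium salt from NCS and Me2S turns only the allylic alcohol into the chloride, the homoallylic alkoxysulfonium ion reverting to the alcohol on work-up, and the alkene geometry is untouched.

Step 3
Reactants: 5 (E)-5-chloro-3-methylpent-3-en-1-ol; 6 2-methylallylmagnesium chloride
Product: 7 (E)-3,7-dimethylocta-3,7-dien-1-ol
Conditions: 6 (2.2 equiv), Li2CuCl4 (3 mol %), THF, −30 → 0 °C
Reagents that add atoms: none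
Why: Copper-catalysed allylic substitution by the symmetrical methallyl Grignard reagent takes the SN2 course at the primary allylic chloride because γ-attack would build a quaternary carbon, the first equivalent of 6 only deprotonating the hydroxyl.

Step 4
Reactants: 7 (E)-3,7-dimethylocta-3,7-dien-1-ol
Product: 8 (E)-8-iodo-2,6-dimethylocta-1,5-diene
Conditions: I2, PPh3, imidazole, CH2Cl2, 0 °C
Reagents that add atoms: iodine, [I][I]
Why: Appel-type iodination (PPh3/I2/imidazole) replaces the primary hydroxyl by SN2 displacement of the oxyphosphonium ion and leaves both alkenes alone.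

Step 5
Reactants: 9 4-methylpent-2-yn-1-ol
Product: 11 (Z)-3-iodo-4-methylpent-2-en-1-ol, via vinylaluminate 10 (not isolated)
Conditions: NaAlH2(OCH2CH2OMe)2, THF, 0 °C → rt; then I2, −78 °C
Reagents that add atoms: iodine, [I][I]
Why: Hydroxyl-directed trans-hydroalumination of the propargylic alcohol puts aluminium on the distal carbon in a five-membered chelate and iodinolysis with retention gives the Z-iodoalkene, iodine cis to CH2OH.

Step 6
Reactants: 8 (E)-8-iodo-2,6-dimethylocta-1,5-diene; 11 (Z)-3-iodo-4-methylpent-2-en-1-ol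
Product: 13 (2E,6E)-3-isopropyl-6,10-dimethylundeca-2,6,10-trien-1-ol, via alkylzinc iodide 12 (not isolated)
Conditions: 8 (1.6 equiv), Zn dust, LiCl, THF, 40 °C; then 11, Pd(OAc)2 (2 mol %), SPhos (4 mol %), THF, rt
Reagents that add atoms: none
Why: Zinc inserts into the primary C–I bond and the palladium-catalysed Negishi sp3–sp2 coupling with the vinyl iodide keeps the alkene geometry, so the chain ends up cis and the isopropyl group trans to CH2OH.

Step 7
Reactants: 13 (2E,6E)-3-isopropyl-6,10-dimethylundeca-2,6,10-trien-1-ol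
Product: 14 [(2S,3S)-3-[(E)-3,7-dimethylocta-3,7-dien-1-yl]-3-isopropyloxiran-2-yl]methanol
Conditions: Ti(OiPr)4 (10 mol %), diethyl L-(+)-tartrate (12 mol %), t-BuOOH, 4 Å molecular sieves, CH2Cl2, −20 °C
Reagents that add atoms: tert-butyl hydroperoxide, CC(C)(C)OO
Why: Sharpless asymmetric epoxidation of the primary allylic alcohol with the L-(+)-tartrate catalyst delivers oxygen to the face that gives the (2S,3S)-epoxy alcohol (the sense known for E-3,3-disubstituted allylic alcohols such as geraniol), which sets C1, while the isolated alkenes do not react.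

Step 8
Reactants: 14 [(2S,3S)-3-[(E)-3,7-dimethylocta-3,7-dien-1-yl]-3-isopropyloxiran-2-yl]methanol
Product: 15 (2R,3S)-2-(chloromethyl)-3-[(E)-3,7-dimethylocta-3,7-dien-1-yl]-3-isopropyloxirane
Conditions: PPh3, CCl4, NaHCO3, reflux
Reagents that add atoms: carbon tetrachloride, ClC(Cl)(Cl)Cl
Why: Appel chlorination with PPh3/CCl4 under bicarbonate buffering converts the primary alcohol into the chloride without opening the acid-sensitive trisubstituted epoxide.

Step 9
Reactants: 15 (2R,3S)-2-(chloromethyl)-3-[(E)-3,7-dimethylocta-3,7-dien-1-yl]-3-isopropyloxirane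
Product: 16 (S,E)-3-isopropyl-6,10-dimethylundeca-6,10-dien-1-yn-3-ol
Conditions: LiN(iPr)2 (3.5 equiv), THF, −78 → −30 °C
Reagents that add atoms: none
Why: Base-induced double elimination of the 2,3-epoxy chloride (deprotonation at the CH2Cl carbon with epoxide opening to a chlorovinyl alkoxide, then loss of HCl) gives the terminal alkyne without breaking the C1–O bond, so C1 keeps its configuration.

Step 10
Reactants: 16 (S,E)-3-isopropyl-6,10-dimethylundeca-6,10-dien-1-yn-3-ol
Product: 18 (R)-1-[(2S,5S)-5-ethynyl-5-isopropyl-2-methyloxolan-2-yl]-4-methylpent-4-en-1-ol, via epoxide 17 (not isolated)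
Conditions: D-fructose-derived Shi ketone (30 mol %), KHSO5, K2CO3, Bu4NHSO4, MeCN/CH2(OMe)2/aq. Na2B4O7 buffer, 0 °C; then camphorsulfonic acid (cat.), CH2Cl2, 0 °C
Reagents that add atoms: potassium peroxymonosulfate, [K+].[O-]S(=O)(=O)OO
Why: Shi epoxidation: the dioxirane of the D-fructose-derived ketone attacks the electron-rich E-trisubstituted C11=C12 alkene through the spiro transition state faster than the 1,1-disubstituted alkene to give the (11R,12R)-epoxide, which the C1 hydroxyl opens under acid catalysis in the 5-exo mode at the tertiary C12 with inversion, so that the oxolane ring is closed and C12 (S) and C11 (R) are set.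

Step 11
Reactants: 19 but-2-yn-1-ol
Product: 21 (Z)-3-iodobut-2-en-1-ol, via vinylaluminate 20 (not isolated)
Conditions: NaAlH2(OCH2CH2OMe)2, THF, 0 °C → rt; then I2, −78 °C
Reagents that add atoms: iodine, [I][I]
Why: As in step 5, hydroxyl-directed trans-hydroalumination and iodinolysis with retention give the Z-iodoalkene.

Step 12
Reactants: 18 (R)-1-[(2S,5S)-5-ethynyl-5-isopropyl-2-methyloxolan-2-yl]-4-methylpent-4-en-1-ol; 21 (Z)-3-iodobut-2-en-1-ol
Product: 22 (Z)-5-[(2S,5S)-5-[(R)-1-hydroxy-4-methylpent-4-en-1-yl]-2-isopropyl-5-methyloxolan-2-yl]-3-methylpent-2-en-4-yn-1-ol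
Conditions: Pd(PPh3)2Cl2 (3 mol %), CuI (6 mol %), Et3N, THF, rt
Reagents that add atoms: none
Why: Sonogashira coupling of the terminal alkyne with the vinyl iodide proceeds with retention of the Z geometry and tolerates both free hydroxyl groups.

Step 13
Reactants: 22 (Z)-5-[(2S,5S)-5-[(R)-1-hydroxy-4-methylpent-4-en-1-yl]-2-isopropyl-5-methyloxolan-2-yl]-3-methylpent-2-en-4-yn-1-ol
Product: 23 [(2R,3S)-3-[[(2S,5S)-5-[(R)-1-hydroxy-4-methylpent-4-en-1-yl]-2-isopropyl-5-methyloxolan-2-yl]ethynyl]-3-methyloxiran-2-yl]methanol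
Conditions: Ti(OiPr)4 (1.1 equiv), diethyl D-(−)-tartrate (1.3 equiv), t-BuOOH, 4 Å molecular sieves, CH2Cl2, −25 °C
Reagents that add atoms: tert-butyl hydroperoxide, CC(C)(C)OO
Why: Sharpless asymmetric epoxidation of the Z-enynol with the D-(−)-tartrate reagent delivers oxygen to the face that gives the (2R,3S)-epoxy alcohol (the sense known for Z-3,3-disubstituted allylic alcohols such as nerol, mirrored), which sets C4, the non-allylic C11 hydroxyl and the other alkenes being inert.

Step 14
Reactants: 23 [(2R,3S)-3-[[(2S,5S)-5-[(R)-1-hydroxy-4-methylpent-4-en-1-yl]-2-isopropyl-5-methyloxolan-2-yl]ethynyl]-3-methyloxiran-2-yl]methanol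
Product: 25 (R,E)-5-[(2S,5S)-5-[(R)-1-hydroxy-4-methylpent-4-en-1-yl]-2-isopropyl-5-methyloxolan-2-yl]-3-methylpent-4-ene-1,3-diol, via ynediol 24 (not isolated)
Conditions: NaAlH2(OCH2CH2OMe)2 (excess), THF, 0 °C → rt
Reagents that add atoms: none
Why: The aluminate bound to the primary oxygen delivers hydride intramolecularly to C5 of the 2,3-epoxy alcohol (1,3-diol, C4–O bond intact) and the propargylic C4 alkoxide so formed directs trans-hydroalumination of the alkyne, which gives the E-C2=C3 alkene on protonation.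

Step 15
Reactants: 25 (R,E)-5-[(2S,5S)-5-[(R)-1-hydroxy-4-methylpent-4-en-1-yl]-2-isopropyl-5-methyloxolan-2-yl]-3-methylpent-4-ene-1,3-diol
Product: 26 (R,E)-3-hydroxy-5-[(2S,5S)-5-[(R)-1-hydroxy-4-methylpent-4-en-1-yl]-2-isopropyl-5-methyloxolan-2-yl]-3-methylpent-4-enal
Conditions: TEMPO (10 mol %), PhI(OAc)2, CH2Cl2, rt
Reagents that add atoms: none
Why: Oxoammonium oxidation (TEMPO with PhI(OAc)2 as terminal oxidant) is selective for the primary alcohol over the hindered secondary C11 hydroxyl, cannot touch the tertiary one and is neutral enough for the dehydration-prone β-hydroxy aldehyde, which is used at once.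

Step 16
Reactants: 26 (R,E)-3-hydroxy-5-[(2S,5S)-5-[(R)-1-hydroxy-4-methylpent-4-en-1-yl]-2-isopropyl-5-methyloxolan-2-yl]-3-methylpent-4-enal
Product: 27 (1S,2E,4R,8S,11R,12S)-4,11-dihydroxy-1,12-epoxycembr-2-en-6-one
Conditions: [Rh(nbd)2]BF4 (10 mol %), DTBM-SEGPHOS (11 mol %) of the handedness required for 8S, H2 (catalyst activation), acetone, 50 °C, slow addition of 26 to 0.002 M
Reagents that add atoms: none
Why: Proposed new method: a cationic monovalent rhodium diphosphine complex should add oxidatively into the aldehyde C6–H bond to give an acyl rhodium hydride held as a five-membered chelate by the C4 hydroxyl (the donor that is meant to hold back decarbonylation), the tethered C7=C8 alkene then inserts into Rh–H with rhodium going to the unsubstituted C7, and C6–C7 reductive elimination releases the ketone. The closest known reaction types are heteroatom-chelated rhodium-catalysed alkene hydroacylation (intermolecular with β-thio and 2-hydroxyaryl aldehydes, intramolecular to seven- and eight-membered ketones with an ether donor) and the enantioselective cyclisation of 4-substituted pent-4-enals, none of which has been shown for a 14-membered ring. The 14-membered carbocycle closes in the endo mode at the alkene (new bond to the terminal CH2, anti-Markovnikov) through a 15-membered rhodacycle. The only new stereocenter, C8, is created in the hydride insertion and is to be controlled by the chiral diphosphine, the remote C1, C4, C11 and C12 centers being expected to exert little bias. The step needs linear regioselectivity, secured by the 1,1-disubstituted alkene (branched insertion would put rhodium on a tertiary carbon), and ring closure instead of oligomerisation, favoured by high dilution and by the oxolane ring and the E-C2=C3 alkene between the quaternary C1 and C4 that pre-fold the chain; the free C11 hydroxyl and the hindered C2=C3 alkene should be spectators.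

Step 17
Reactants: 27 (1S,2E,4R,8S,11R,12S)-4,11-dihydroxy-1,12-epoxycembr-2-en-6-one
Product: 28 (1S,2E,4R,8S,11R,12S)-11-acetoxy-4-hydroxy-1,12-epoxycembr-2-en-6-one
Conditions: Ac2O, pyridine, DMAP (cat.), CH2Cl2, 0 °C
Reagents that add atoms: acetic anhydride, CC(=O)OC(C)=O
Why: DMAP-catalysed acetylation esterifies the secondary C11 hydroxyl far faster than the tertiary C4 hydroxyl under conditions too mild for retro-aldol cleavage of the β-hydroxy ketone.

**Compound list**

1 | but-3-yn-1-ol | C#CCCO | starting material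
2 | alkenylalane, dimethyl[(E)-4-(dimethylaluminiooxy)-2-methylbut-1-en-1-yl]alane | C[Al](C)OCC/C(C)=C/[Al](C)C | intermediate
3 | lithium alkenylalanate (n-butyl ate complex of 2) | [Li+].CCCC[Al-](C)(C)/C=C(\C)CCO[Al](C)C | intermediate
4 | (E)-3-methylpent-2-ene-1,5-diol | OCC/C(C)=C/CO | intermediate
5 | (E)-5-chloro-3-methylpent-3-en-1-ol | OCC/C(C)=C/CCl | intermediate
6 | 2-methylallylmagnesium chloride | CC(=C)C[Mg]Cl | starting material
7 | (E)-3,7-dimethylocta-3,7-dien-1-ol | OCC/C(C)=C/CCC(C)=C | intermediate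
8 | (E)-8-iodo-2,6-dimethylocta-1,5-diene | ICC/C(C)=C/CCC(C)=C | intermediate
9 | 4-methylpent-2-yn-1-ol | CC(C)C#CCO | starting material
10 | vinylaluminate, sodium 3-isopropyl-2,2-bis(2-methoxyethoxy)-2,5-dihydro-1,2-oxaaluminol-2-uide | CC(C)C1=CCO[Al-]1(OCCOC)OCCOC.[Na+] | intermediate
11 | (Z)-3-iodo-4-methylpent-2-en-1-ol | OC/C=C(\I)C(C)C | intermediate
12 | alkylzinc iodide, [(E)-3,7-dimethylocta-3,7-dien-1-yl]zinc iodide | I[Zn]CC/C(C)=C/CCC(C)=C | intermediate
13 | (2E,6E)-3-isopropyl-6,10-dimethylundeca-2,6,10-trien-1-ol | OC/C=C(\CC/C(C)=C/CCC(C)=C)C(C)C | intermediate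
14 | [(2S,3S)-3-[(E)-3,7-dimethylocta-3,7-dien-1-yl]-3-isopropyloxiran-2-yl]methanol | OC[C@@H]1O[C@@]1(CC/C(C)=C/CCC(C)=C)C(C)C | intermediate
15 | (2R,3S)-2-(chloromethyl)-3-[(E)-3,7-dimethylocta-3,7-dien-1-yl]-3-isopropyloxirane | ClC[C@@H]1O[C@@]1(CC/C(C)=C/CCC(C)=C)C(C)C | intermediate
16 | (S,E)-3-isopropyl-6,10-dimethylundeca-6,10-dien-1-yn-3-ol | C=C(C)CC/C=C(\C)CC[C@@](O)(C#C)C(C)C | intermediate
17 | epoxide, (S)-3-isopropyl-5-[(2R,3R)-2-methyl-3-(3-methylbut-3-en-1-yl)oxiran-2-yl]pent-1-yn-3-ol | C=C(C)CC[C@H]1O[C@]1(C)CC[C@@](O)(C#C)C(C)C | intermediate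
18 | (R)-1-[(2S,5S)-5-ethynyl-5-isopropyl-2-methyloxolan-2-yl]-4-methylpent-4-en-1-ol | C=C(C)CC[C@@H](O)[C@]1(C)CC[C@@](C#C)(C(C)C)O1 | intermediate
19 | but-2-yn-1-ol | CC#CCO | starting material
20 | vinylaluminate, sodium 2,2-bis(2-methoxyethoxy)-3-methyl-2,5-dihydro-1,2-oxaaluminol-2-uide | CC1=CCO[Al-]1(OCCOC)OCCOC.[Na+] | intermediate
21 | (Z)-3-iodobut-2-en-1-ol | OC/C=C(\I)C | intermediate
22 | (Z)-5-[(2S,5S)-5-[(R)-1-hydroxy-4-methylpent-4-en-1-yl]-2-isopropyl-5-methyloxolan-2-yl]-3-methylpent-2-en-4-yn-1-ol | C=C(C)CC[C@@H](O)[C@]1(C)CC[C@@](C#C/C(C)=C\CO)(C(C)C)O1 | intermediate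
23 | [(2R,3S)-3-[[(2S,5S)-5-[(R)-1-hydroxy-4-methylpent-4-en-1-yl]-2-isopropyl-5-methyloxolan-2-yl]ethynyl]-3-methyloxiran-2-yl]methanol | C=C(C)CC[C@@H](O)[C@]1(C)CC[C@@](C#C[C@]2(C)O[C@@H]2CO)(C(C)C)O1 | intermediate
24 | ynediol, (R)-5-[(2S,5S)-5-[(R)-1-hydroxy-4-methylpent-4-en-1-yl]-2-isopropyl-5-methyloxolan-2-yl]-3-methylpent-4-yne-1,3-diol | C=C(C)CC[C@@H](O)[C@]1(C)CC[C@@](C#C[C@](C)(O)CCO)(C(C)C)O1 | intermediate
25 | (R,E)-5-[(2S,5S)-5-[(R)-1-hydroxy-4-methylpent-4-en-1-yl]-2-isopropyl-5-methyloxolan-2-yl]-3-methylpent-4-ene-1,3-diol | C=C(C)CC[C@@H](O)[C@]1(C)CC[C@@](/C=C/[C@](C)(O)CCO)(C(C)C)O1 | intermediate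
26 | (R,E)-3-hydroxy-5-[(2S,5S)-5-[(R)-1-hydroxy-4-methylpent-4-en-1-yl]-2-isopropyl-5-methyloxolan-2-yl]-3-methylpent-4-enal | C=C(C)CC[C@@H](O)[C@]1(C)CC[C@@](/C=C/[C@](C)(O)CC=O)(C(C)C)O1 | intermediate
27 | (1S,2E,4R,8S,11R,12S)-4,11-dihydroxy-1,12-epoxycembr-2-en-6-one | O[C@@H]1CC[C@H](C)CC(=O)C[C@@](C)(O)/C=C/[C@@]2(C(C)C)CC[C@]1(C)O2 | intermediate
28 | (1S,2E,4R,8S,11R,12S)-11-acetoxy-4-hydroxy-1,12-epoxycembr-2-en-6-one | CC(=O)O[C@@H]1CC[C@H](C)CC(=O)C[C@@](C)(O)/C=C/[C@@]2(C(C)C)CC[C@]1(C)O2 | target

**Step count**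

Total: 17 steps. Longest linear sequence: 15 steps (1–4, 6–10, 12–17).

**Steps most likely to fail**

Step 16 (proposed new method). What may go wrong: decarbonylation of the acyl rhodium hydride before the slow intramolecular alkene capture, rhodium hydride-induced migration of the C7=C8 alkene into the chain, oligomerisation, or poor facial selectivity at C8. The fallback uses known reaction types, closes the same bond and sets C8 afterwards; it sets out from aldehyde 26 and comes back at the target 28. Aldehyde 26 is acetylated at O11 (Ac2O, pyridine, DMAP) to the acetoxy aldehyde F1. Me2AlCl in CH2Cl2 at −78 °C under high dilution closes the ring by an intramolecular carbonyl–ene reaction (C6–C7 bond, hydrogen taken from the C8 methyl) to the macrocyclic homoallylic alcohol F2. Dess–Martin periodinane oxidises it to the β,γ-unsaturated ketone F3, and DABCO moves the double bond into conjugation to give the (E)-enone F4. Copper hydride conjugate reduction (Cu(OAc)2, DTBM-SEGPHOS, polymethylhydrosiloxane, t-BuOH, toluene) then sets C8 under ligand control and gives 28.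

Step 14. What may go wrong: SN2′ delivery of hydride to the alkynyl epoxide (allene formation), β-elimination of the alkenylaluminate towards the ring oxygen at C1, or stalling of the trans-hydroalumination at the hindered alkyne. The fallback installs the E-alkene before the epoxide; it sets out from alkyne 18 and comes back at triol 25. Palladium-catalysed hydrostannation of 18 (Bu3SnH, Pd(PPh3)2Cl2, THF) gives the (E)-vinylstannane F5. Stille coupling with iodide 21 (Pd(PPh3)4, CuI, CsF, DMF) gives the (2Z,4E)-dienol F6. Sharpless epoxidation (Ti(OiPr)4, diethyl D-(−)-tartrate, t-BuOOH) gives the vinyl epoxy alcohol F7. NaAlH2(OCH2CH2OMe)2 then only has to open the epoxide at C5 and gives 25.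

Step 6. What may go wrong: protonolysis of the alkylzinc by the free hydroxyl, and slow coupling at the isopropyl-flanked vinyl iodide with reduction or β-hydride elimination taking over. The fallback makes the trisubstituted alkene by iron-catalysed coupling of an enol triflate; it sets out from iodide 8 and comes back at allylic alcohol 13. Purchased ethyl 4-methyl-3-oxopentanoate is converted with Tf2O and aqueous LiOH into the (Z)-enol triflate F8. Iodide 8 is converted with Mg in THF into the Grignard reagent F9, which is coupled with F8 under Fe(acac)3 catalysis (THF/NMP, −30 °C) with retention to the (E)-enoate F10. Reduction of F10 with iBu2AlH gives 13.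

Further compounds
F1 | step 16 | (R)-1-[(2S,5S)-5-[(R,E)-3-hydroxy-3-methyl-5-oxopent-1-en-1-yl]-5-isopropyl-2-methyloxolan-2-yl]-4-methylpent-4-en-1-yl acetate | C=C(C)CC[C@@H](OC(C)=O)[C@]1(C)CC[C@@](/C=C/[C@](C)(O)CC=O)(C(C)C)O1
F2 | step 16 | (1S,2E,4R,11R,12S)-11-acetoxy-1,12-epoxycembra-2,8(19)-diene-4,6-diol (both C6 epimers) | CC(=O)O[C@@H]1CCC(=C)CC(O)C[C@@](C)(O)/C=C/[C@@]2(C(C)C)CC[C@]1(C)O2
F3 | step 16 | (1S,2E,4R,11R,12S)-11-acetoxy-4-hydroxy-1,12-epoxycembra-2,8(19)-dien-6-one | CC(=O)O[C@@H]1CCC(=C)CC(=O)C[C@@](C)(O)/C=C/[C@@]2(C(C)C)CC[C@]1(C)O2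
F4 | step 16 | (1S,2E,4R,7E,11R,12S)-11-acetoxy-4-hydroxy-1,12-epoxycembra-2,7-dien-6-one | CC(=O)O[C@@H]1CC/C(C)=C/C(=O)C[C@@](C)(O)/C=C/[C@@]2(C(C)C)CC[C@]1(C)O2
F5 | step 14 | (R)-1-[(2S,5S)-5-isopropyl-2-methyl-5-[(E)-2-(tributylstannyl)ethenyl]oxolan-2-yl]-4-methylpent-4-en-1-ol | C=C(C)CC[C@@H](O)[C@]1(C)CC[C@@](/C=C/[Sn](CCCC)(CCCC)CCCC)(C(C)C)O1
F6 | step 14 | (2Z,4E)-5-[(2S,5S)-5-[(R)-1-hydroxy-4-methylpent-4-en-1-yl]-2-isopropyl-5-methyloxolan-2-yl]-3-methylpenta-2,4-dien-1-ol | C=C(C)CC[C@@H](O)[C@]1(C)CC[C@@](/C=C/C(C)=C\CO)(C(C)C)O1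
F7 | step 14 | [(2R,3S)-3-[(E)-2-[(2S,5S)-5-[(R)-1-hydroxy-4-methylpent-4-en-1-yl]-2-isopropyl-5-methyloxolan-2-yl]ethenyl]-3-methyloxiran-2-yl]methanol | C=C(C)CC[C@@H](O)[C@]1(C)CC[C@@](/C=C/[C@]2(C)O[C@@H]2CO)(C(C)C)O1
F8 | step 6 | ethyl (Z)-4-methyl-3-(trifluoromethylsulfonyloxy)pent-2-enoate | CCOC(=O)/C=C(\OS(=O)(=O)C(F)(F)F)C(C)C
F9 | step 6 | [(E)-3,7-dimethylocta-3,7-dien-1-yl]magnesium iodide | I[Mg]CC/C(C)=C/CCC(C)=C
F10 | step 6 | ethyl (2E,6E)-3-isopropyl-6,10-dimethylundeca-2,6,10-trienoate | CCOC(=O)/C=C(\CC/C(C)=C/CCC(C)=C)C(C)C
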